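**Plan**

1. Numbering: ring B is C5–C6–C7–C8–C9–C10 and ring C is O–C8–C9–C11–C12–C13; C10 bears CH3 and the C1–C2 acetic acid arm, C5 bears C4(CH3)2–C3O2H, C13 bears CH3 and the C14=C15 vinyl group.
2. Cuts: the acids go back to a C2 silyl ether and a C3 silylethyl ester, the vinyl group to a 14,15-diol, and then the O–C13 bond of ring C is cut. C13 is a fully substituted ether carbon (CH3, C12, C14, O) lying 1,5 to the tertiary C8 oxygen through C9–C11–C12, so the C8 hydroxyl can open a 13,14-epoxide at C13 and close the six-membered ring.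
3. Further cuts: C13–CH3 and C14–C15 (alkyne carbometalation, formaldehyde), C8–CH3, C9–C11 (allylation), C10–CH3 (conjugate addition), C4–C5 ([3,3] shift), C10–C1 (oxirane opening), back to cyclohex-2-en-1-one.
4. Forward: ring B is the starting ring and is substituted in the order C1–C2 arm, C4 unit, C8 carbonyl, C10 methyl, C9 allyl, C8 methyl; the C9 chain is grown to the (E)-allylic alcohol, ring C is closed, and the end groups are set last.
5. Stereochemistry: C9–O from CBS reduction, relayed to C5 by the suprafacial Ireland–Claisen shift; C10, C9 and C8 by attack on the ring face opposite the C5 side chain and the C10 arm; C13 by Sharpless epoxidation (L-(+)-tartrate) and inversion in the ring closure; C14 is erased by the olefination.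

Key step: step 15

Remark: read from the SMILES, the C5 side chain is cis to the C10 acetic acid arm and trans to the C10 methyl group (5S,8R,9R,10S,13R), and the route is built for this arrangement.
Abbreviations: β = ring face of the C10 methyl group; TBS = tert-butyldimethylsilyl; TBSO = TBS ether oxygen; TMSE = 2-(trimethylsilyl)ethyl. In the cyclohexane names C1, C2, C3, C4 are C5, C10, C9, C8 of the numbering above.

**Route**

Step 1
Reactants: 1 cyclohex-2-en-1-one
Product: 2 2-iodocyclohex-2-en-1-one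
Conditions: I2, pyridine, CH2Cl2, 0 °C to rt
Reagents that add atoms: iodine, II
Why: α-iodination of an enone through pyridine conjugate addition, iodination of the resulting enolate and elimination is a standard route to 2-iodoenones.

Step 2
Reactants: 2 2-iodocyclohex-2-en-1-one
Product: 3 (R)-2-iodocyclohex-2-en-1-ol
Conditions: (S)-2-methyl-CBS-oxazaborolidine (cat.), BH3·SMe2, THF, −20 °C; MeOH
Reagents that add atoms: none
Why: CBS reduction, in which the α-iodovinyl group acts as the large ketone substituent, should deliver hydride to one carbonyl face and set the carbinol carbon (the later C9) as R.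

Step 3
Reactants: 3 (R)-2-iodocyclohex-2-en-1-ol; 4 oxirane
Product: 6 (R)-2-(2-hydroxyethyl)cyclohex-2-en-1-ol, via dilithio alkoxide 5 (not isolated)
Conditions: MeLi (1 equiv) then t-BuLi (2 equiv), Et2O/THF, −78 °C; 4, −78 to 0 °C; H2O
Reagents that add atoms: oxirane (4), C1CO1
Why: iodine–lithium exchange on the preformed lithium alkoxide gives an alkenyllithium that opens oxirane at carbon (alkylation of a vinyllithium by an epoxide), which attaches the C1–C2 arm to the future C10 without touching the carbinol stereocentre.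

Step 4
Reactants: 6 allylic diol; 7 2-methylpropanoyl chloride
Product: 9 (R)-2-[2-(TBSO)ethyl]cyclohex-2-en-1-yl 2-methylpropanoate, via primary silyl ether 8 (not isolated)
Conditions: TBSCl, imidazole, CH2Cl2, 0 °C; then 7, Et3N, DMAP, 0 °C to rt
Reagents that add atoms: tert-butyldimethylsilyl chloride, CC(C)(C)[Si](C)(C)Cl; 2-methylpropanoyl chloride (7), CC(C)C(Cl)=O
Why: silylation is selective for the primary hydroxyl and the remaining secondary allylic alcohol is then acylated in the same flask, two routine hydroxyl derivatisations that leave the stereocentre untouched.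

Step 5
Reactants: 9 allylic isobutyrate
Product: 13 TMSE 2-{(1S)-2-[2-(TBSO)ethyl]cyclohex-2-en-1-yl}-2-methylpropanoate, via silyl ketene acetal 10 (not isolated), via trimethylsilyl ester 11 (not isolated), via carboxylic acid 12 (not isolated)
Conditions: LDA, THF, −78 °C; TMSCl/Et3N; −78 to 60 °C; aq. NaOH then pH 4 buffer; crude acid, PPh3, DIAD, 2-(trimethylsilyl)ethanol, THF, 0 °C to rt
Reagents that add atoms: 2-(trimethylsilyl)ethanol, C[Si](C)(C)CCO
Why: Ireland–Claisen rearrangement of the silyl ketene acetal runs suprafacially through a six-membered transition state, so the C4–C5 bond forms on the ring face that carried the C9–O bond and C5 is set as S, and the hindered acid is then esterified by Mitsunobu O-alkylation, which needs no attack at the crowded carbonyl carbon.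

Step 6
Reactants: 13 cyclohexenyl TMSE ester
Product: 14 TMSE 2-{(1S)-2-[2-(TBSO)ethyl]-4-oxocyclohex-2-en-1-yl}-2-methylpropanoate
Conditions: Rh2(cap)4 (cap = caprolactamate, 1 mol%), t-BuOOH, K2CO3, CH2Cl2, rt
Reagents that add atoms: tert-butyl hydroperoxide, CC(C)(C)OO
Why: catalytic allylic oxidation by tert-butylperoxyl radicals attacks the ring methylene next to the unsubstituted alkene carbon (C8), as in the conversion of 1-alkylcyclohexenes into 3-alkylcyclohex-2-enones, and should give the C8 enone with C5 unchanged.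

Step 7
Reactants: 14 enone
Product: 15 TMSE 2-{(1S,2S)-2-[2-(TBSO)ethyl]-2-methyl-4-(trimethylsilyloxy)cyclohex-3-en-1-yl}-2-methylpropanoate
Conditions: Me2CuLi (from CuI and 2 MeLi), TMSCl, THF, −78 to −30 °C; Et3N
Reagents that add atoms: methyllithium (as lithium dimethylcuprate), [Li]C; chlorotrimethylsilane, C[Si](C)(C)Cl
Why: chlorosilane-accelerated cuprate 1,4-addition to a 4-substituted cyclohexenone occurs anti to the C5 side chain, which allylic strain with the C10 arm holds pseudoaxial, so C10 is set as S with methyl β and the arm cis to the C5 group, and the enolate is kept regiodefined as its silyl enol ether.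

Step 8
Reactants: 15 silyl enol ether; 16 allyl methyl carbonate
Product: 17 TMSE 2-{(1S,2S,3R)-2-[2-(TBSO)ethyl]-2-methyl-4-oxo-3-(prop-2-en-1-yl)cyclohexyl}-2-methylpropanoate
Conditions: 16, Pd2(dba)3·CHCl3 (2.5 mol%), dppe, THF, 65 °C
Reagents that add atoms: allyl methyl carbonate (16), C=CCOC(=O)OC
Why: Tsuji allylation of a silyl enol ether, in which zerovalent palladium turns the carbonate into a π-allyl complex and methoxide, the methoxide unmasks the C8–C9 enolate, and the enolate is allylated at C9 under neutral conditions on the β face, away from the axial C10 arm and the C5 side chain, which sets C9 as R.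

Step 9
Reactants: 17 allyl ketone
Product: 18 TMSE 2-{(1S,2S,3R,4R)-2-[2-(TBSO)ethyl]-4-hydroxy-2,4-dimethyl-3-(prop-2-en-1-yl)cyclohexyl}-2-methylpropanoate
Conditions: MeCeCl2 (from MeLi and CeCl3), THF, −78 °C; aq. NH4Cl
Reagents that add atoms: methyllithium (as methylcerium dichloride), [Li]C
Why: organocerium 1,2-addition to a hindered enolisable ketone; in the chair with the C5 group equatorial the C10 arm is axial and blocks the α face of C8, so methyl should enter equatorially from the β face and the hydroxyl end up α (C8 R), while the neopentylic ester is too hindered to react at −78 °C.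

Step 10
Reactants: 18 tertiary alcohol
Product: 20 TMSE 2-{(1S,2S,3R,4R)-2-[2-(TBSO)ethyl]-4-hydroxy-3-(3-hydroxypropyl)-2,4-dimethylcyclohexyl}-2-methylpropanoate, via B-alkyl-9-BBN adduct 19 (not isolated)
Conditions: 9-BBN, THF, 0 °C to rt; then NaOH, H2O2, 0 °C
Reagents that add atoms: hydrogen peroxide, OO
Why: anti-Markovnikov hydroboration–oxidation of the only alkene in the molecule.

Step 11
Reactants: 20 diol
Product: 21 TMSE 2-{(1S,2S,3R,4R)-2-[2-(TBSO)ethyl]-4-hydroxy-2,4-dimethyl-3-(3-oxopropyl)cyclohexyl}-2-methylpropanoate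
Conditions: Dess–Martin oxidation, periodinane (1.2 equiv), CH2Cl2, 0 °C
Reagents that add atoms: none
Why: Dess–Martin oxidation converts the primary alcohol into the aldehyde and cannot touch the tertiary C8 hydroxyl, the product being handled as its aldehyde–lactol mixture.

Step 12
Reactants: 21 hydroxy aldehyde
Product: 22 TMSE 2-{(1S,2S,3R,4R)-3-(but-3-yn-1-yl)-2-[2-(TBSO)ethyl]-4-hydroxy-2,4-dimethylcyclohexyl}-2-methylpropanoate
Conditions: dimethyl (1-diazo-2-oxopropyl)phosphonate, K2CO3, MeOH, 0 °C to rt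
Reagents that add atoms: dimethyl (1-diazo-2-oxopropyl)phosphonate, CC(=O)C(=[N+]=[N-])P(=O)(OC)OC
Why: the Ohira–Bestmann variant of the Seyferth–Gilbert homologation takes the aldehyde, also from its lactol form, to the terminal alkyne under mild base and adds C14.

Step 13
Reactants: 22 alkyne
Product: 25 TMSE 2-{(1S,2S,3R,4R)-2-[2-(TBSO)ethyl]-4-hydroxy-3-[(3E)-5-hydroxy-3-methylpent-3-en-1-yl]-2,4-dimethylcyclohexyl}-2-methylpropanoate, via alkenylalane 23 (not isolated), via lithium alkenylalanate 24 (not isolated)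
Conditions: AlMe3, Cp2ZrCl2, CH2Cl2, 0 °C to rt; volatiles removed; n-BuLi, hexane/THF, −78 °C; (CH2O)n, −78 °C to rt
Reagents that add atoms: trimethylaluminium, C[Al](C)C; formaldehyde (as paraformaldehyde), C=O
Why: Negishi zirconium-catalysed carboalumination adds methyl and aluminium syn across the terminal alkyne with methyl at C13, and hydroxymethylation of the derived alanate occurs with retention, so the (E)-trisubstituted allylic alcohol should form without a geometric mixture.

Step 14
Reactants: 25 (E)-allylic alcohol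
Product: 26 TMSE 2-{(1S,2S,3R,4R)-2-[2-(TBSO)ethyl]-4-hydroxy-3-{2-[(2S,3S)-3-(hydroxymethyl)-2-methyloxiran-2-yl]ethyl}-2,4-dimethylcyclohexyl}-2-methylpropanoate
Conditions: Ti(OiPr)4, L-(+)-diethyl tartrate, t-BuOOH, 4 Å molecular sieves, CH2Cl2, −20 °C
Reagents that add atoms: tert-butyl hydroperoxide, CC(C)(C)OO
Why: Sharpless asymmetric epoxidation of an (E)-3-methylalk-2-en-1-ol of the geraniol type, for which L-(+)-tartrate delivers oxygen to the face that gives the (2S,3S)-epoxy alcohol, here (13S,14S), under reagent control and independently of the remote ring stereocentres.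

Step 15
Reactants: 26 (13S,14S)-epoxy alcohol
Product: 27 TMSE 2-{(2R,4aR,5S,6S,8aR)-5-[2-(TBSO)ethyl]-2-[(1S)-1,2-dihydroxyethyl]-2,5,8a-trimethyloctahydro-2H-chromen-6-yl}-2-methylpropanoate
Conditions: camphorsulfonic acid (10 mol%), CH2Cl2, 0 °C to rt
Reagents that add atoms: none
Why: Protonation of the epoxide oxygen weakens the C13–O bond, C13 being the tertiary and better cation-stabilising carbon, and the C8 hydroxyl oxygen attacks C13 from the side opposite the leaving oxygen; the closest known reaction type is the acid-catalysed intramolecular opening of a trisubstituted 2,3-epoxy alcohol at its more substituted carbon by a tethered hydroxyl, the usual way to oxygen-bridged terpenoid and polyether rings. Ring C (O–C8–C9–C11–C12–C13) closes in the 6-exo-tet mode, whereas attack at C14 would be a 7-endo closure at the carbon that carries less positive charge. C13 is the new stereocentre of the ring and is set by the epoxide installed with L-(+)-tartrate, the 13S epoxide carbon being inverted to 13R, so its configuration does not depend on the conformational energies of the product; C14 reacts with retention and is removed later. The step needs regioselectivity for C13 over C14, secured by the tertiary centre and the ring size, and a cyclisation that outruns rearrangement of the protonated epoxide and loss of the silyl ether, secured by the 1,5 placement of the C8 oxygen and C13 and by a low acid loading in an aprotic solvent. Ring B must turn the C8–O and C9–C11 bonds gauche, which moves the C5 side chain out of its equatorial position, so the closure is expected to be slower than in a trans-decalin and the mixture is kept cold until the epoxide is consumed.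

Step 16
Reactants: 27 bicyclic ether diol
Product: 28 TMSE 2-{(2R,4aR,5S,6S,8aR)-5-[2-(TBSO)ethyl]-2,5,8a-trimethyl-2-[(4S)-2-thioxo-1,3-dioxolan-4-yl]octahydro-2H-chromen-6-yl}-2-methylpropanoate
Conditions: 1,1'-thiocarbonyldiimidazole, DMAP (cat.), toluene, 80 °C
Reagents that add atoms: 1,1'-thiocarbonyldiimidazole, S=C(n1ccnc1)n1ccnc1
Why: a 1,2-diol and thiocarbonyldiimidazole give the five-membered thionocarbonate, the first stage of the Corey–Winter olefination, without involving C13.

Step 17
Reactants: 28 cyclic thionocarbonate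
Product: 29 TMSE 2-{(2R,4aR,5S,6S,8aR)-5-[2-(TBSO)ethyl]-2-ethenyl-2,5,8a-trimethyloctahydro-2H-chromen-6-yl}-2-methylpropanoate
Conditions: P(OMe)3, 110 °C
Reagents that add atoms: none
Why: Corey–Winter fragmentation, in which the phosphite removes sulfur and the resulting carbene loses CO2, should form the C14=C15 vinyl group, C13 keeping its configuration because none of its bonds is broken.

Step 18
Reactants: 29 vinyl ether
Product: 30 2-[(2R,4aR,5S,6S,8aR)-2-ethenyl-5-(2-hydroxyethyl)-2,5,8a-trimethyloctahydro-2H-chromen-6-yl]-2-methylpropanoic acid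
Conditions: TBAF, THF, rt to 40 °C; aq. HCl to pH 3
Reagents that add atoms: none
Why: fluoride cleaves the silyl ether and also the TMSE ester, the latter by attack at silicon and loss of ethene, so the hindered C3 carboxyl is released without hydrolysis at its carbonyl carbon.

Step 19
Reactants: 30 hydroxy acid
Product: 31 2-[(2R,4aR,5S,6S,8aR)-5-(carboxymethyl)-2-ethenyl-2,5,8a-trimethyloctahydro-2H-chromen-6-yl]-2-methylpropanoic acid (target)
Conditions: TEMPO (cat.), PhI(OAc)2, MeCN/H2O, rt
Reagents that add atoms: water, O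
Why: TEMPO-catalysed oxidation with a hypervalent iodine co-oxidant takes the primary alcohol through the aldehyde hydrate to the acid and is compatible with the vinyl group, the tertiary allylic ether and the free C3 acid.

**Compound list**

1 | cyclohex-2-en-1-one | O=C1C=CCCC1 | starting material
2 | 2-iodocyclohex-2-en-1-one | O=C1CCCC=C1I | intermediate
3 | (R)-2-iodocyclohex-2-en-1-ol | O[C@@H]1CCCC=C1I | intermediate
4 | oxirane | C1CO1 | starting material
5 | lithium (R)-2-lithiocyclohex-2-en-1-olate (dilithio alkoxide) | [Li]O[C@@H]1CCCC=C1[Li] | intermediate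
6 | (R)-2-(2-hydroxyethyl)cyclohex-2-en-1-ol | O[C@@H]1CCCC=C1CCO | intermediate
7 | 2-methylpropanoyl chloride | CC(C)C(Cl)=O | starting material
8 | (R)-2-[2-(TBSO)ethyl]cyclohex-2-en-1-ol | O[C@@H]1CCCC=C1CCO[Si](C)(C)C(C)(C)C | intermediate
9 | (R)-2-[2-(TBSO)ethyl]cyclohex-2-en-1-yl 2-methylpropanoate | CC(C)C(=O)O[C@@H]1CCCC=C1CCO[Si](C)(C)C(C)(C)C | intermediate
10 | trimethylsilyl ketene acetal of 9 | CC(C)=C(O[Si](C)(C)C)O[C@@H]1CCCC=C1CCO[Si](C)(C)C(C)(C)C | intermediate
11 | trimethylsilyl 2-{(1S)-2-[2-(TBSO)ethyl]cyclohex-2-en-1-yl}-2-methylpropanoate | C[Si](C)(C)OC(=O)C(C)(C)[C@H]1CCCC=C1CCO[Si](C)(C)C(C)(C)C | intermediate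
12 | 2-{(1S)-2-[2-(TBSO)ethyl]cyclohex-2-en-1-yl}-2-methylpropanoic acid | OC(=O)C(C)(C)[C@H]1CCCC=C1CCO[Si](C)(C)C(C)(C)C | intermediate
13 | TMSE 2-{(1S)-2-[2-(TBSO)ethyl]cyclohex-2-en-1-yl}-2-methylpropanoate | C[Si](C)(C)CCOC(=O)C(C)(C)[C@H]1CCCC=C1CCO[Si](C)(C)C(C)(C)C | intermediate
14 | TMSE 2-{(1S)-2-[2-(TBSO)ethyl]-4-oxocyclohex-2-en-1-yl}-2-methylpropanoate | C[Si](C)(C)CCOC(=O)C(C)(C)[C@H]1CCC(=O)C=C1CCO[Si](C)(C)C(C)(C)C | intermediate
15 | TMSE 2-{(1S,2S)-2-[2-(TBSO)ethyl]-2-methyl-4-(trimethylsilyloxy)cyclohex-3-en-1-yl}-2-methylpropanoate | C[Si](C)(C)OC1=C[C@@](C)(CCO[Si](C)(C)C(C)(C)C)[C@@H](C(C)(C)C(=O)OCC[Si](C)(C)C)CC1 | intermediate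
16 | allyl methyl carbonate | C=CCOC(=O)OC | starting material
17 | TMSE 2-{(1S,2S,3R)-2-[2-(TBSO)ethyl]-2-methyl-4-oxo-3-(prop-2-en-1-yl)cyclohexyl}-2-methylpropanoate | C=CC[C@@H]1[C@@](C)(CCO[Si](C)(C)C(C)(C)C)[C@@H](C(C)(C)C(=O)OCC[Si](C)(C)C)CCC1=O | intermediate
18 | TMSE 2-{(1S,2S,3R,4R)-2-[2-(TBSO)ethyl]-4-hydroxy-2,4-dimethyl-3-(prop-2-en-1-yl)cyclohexyl}-2-methylpropanoate | C=CC[C@@H]1[C@@](C)(CCO[Si](C)(C)C(C)(C)C)[C@@H](C(C)(C)C(=O)OCC[Si](C)(C)C)CC[C@@]1(C)O | intermediate
19 | B-alkyl-9-borabicyclo[3.3.1]nonane adduct of 18 (boron on the terminal carbon of the former allyl group) | B1(CCC[C@@H]2[C@@](C)(CCO[Si](C)(C)C(C)(C)C)[C@@H](C(C)(C)C(=O)OCC[Si](C)(C)C)CC[C@@]2(C)O)C3CCCC1CCC3 | intermediate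
20 | TMSE 2-{(1S,2S,3R,4R)-2-[2-(TBSO)ethyl]-4-hydroxy-3-(3-hydroxypropyl)-2,4-dimethylcyclohexyl}-2-methylpropanoate | OCCC[C@@H]1[C@@](C)(CCO[Si](C)(C)C(C)(C)C)[C@@H](C(C)(C)C(=O)OCC[Si](C)(C)C)CC[C@@]1(C)O | intermediate
21 | TMSE 2-{(1S,2S,3R,4R)-2-[2-(TBSO)ethyl]-4-hydroxy-2,4-dimethyl-3-(3-oxopropyl)cyclohexyl}-2-methylpropanoate (in equilibrium with its lactol) | O=CCC[C@@H]1[C@@](C)(CCO[Si](C)(C)C(C)(C)C)[C@@H](C(C)(C)C(=O)OCC[Si](C)(C)C)CC[C@@]1(C)O | intermediate
22 | TMSE 2-{(1S,2S,3R,4R)-3-(but-3-yn-1-yl)-2-[2-(TBSO)ethyl]-4-hydroxy-2,4-dimethylcyclohexyl}-2-methylpropanoate | C#CCC[C@@H]1[C@@](C)(CCO[Si](C)(C)C(C)(C)C)[C@@H](C(C)(C)C(=O)OCC[Si](C)(C)C)CC[C@@]1(C)O | intermediate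
23 | (E)-alkenyldimethylalane from 22 (C14–Al, C13–CH3, C8–O–AlMe2) | C/C(CC[C@@H]1[C@@](C)(CCO[Si](C)(C)C(C)(C)C)[C@@H](C(C)(C)C(=O)OCC[Si](C)(C)C)CC[C@@]1(C)O[Al](C)C)=C\[Al](C)C | intermediate
24 | lithium butyl(alkenyl)dimethylalanate from 23 | [Li+].C/C(CC[C@@H]1[C@@](C)(CCO[Si](C)(C)C(C)(C)C)[C@@H](C(C)(C)C(=O)OCC[Si](C)(C)C)CC[C@@]1(C)O[Al](C)C)=C\[Al-](C)(C)CCCC | intermediate
25 | TMSE 2-{(1S,2S,3R,4R)-2-[2-(TBSO)ethyl]-4-hydroxy-3-[(3E)-5-hydroxy-3-methylpent-3-en-1-yl]-2,4-dimethylcyclohexyl}-2-methylpropanoate | C/C(CC[C@@H]1[C@@](C)(CCO[Si](C)(C)C(C)(C)C)[C@@H](C(C)(C)C(=O)OCC[Si](C)(C)C)CC[C@@]1(C)O)=C\CO | intermediate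
26 | TMSE 2-{(1S,2S,3R,4R)-2-[2-(TBSO)ethyl]-4-hydroxy-3-{2-[(2S,3S)-3-(hydroxymethyl)-2-methyloxiran-2-yl]ethyl}-2,4-dimethylcyclohexyl}-2-methylpropanoate (13S,14S-epoxy alcohol) | OC[C@@H]1O[C@@]1(C)CC[C@@H]2[C@@](C)(CCO[Si](C)(C)C(C)(C)C)[C@@H](C(C)(C)C(=O)OCC[Si](C)(C)C)CC[C@@]2(C)O | intermediate
27 | TMSE 2-{(2R,4aR,5S,6S,8aR)-5-[2-(TBSO)ethyl]-2-[(1S)-1,2-dihydroxyethyl]-2,5,8a-trimethyloctahydro-2H-chromen-6-yl}-2-methylpropanoate | OC[C@H](O)[C@@]1(C)CC[C@@H]2[C@@](C)(CCO[Si](C)(C)C(C)(C)C)[C@@H](C(C)(C)C(=O)OCC[Si](C)(C)C)CC[C@@]2(C)O1 | intermediate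
28 | TMSE 2-{(2R,4aR,5S,6S,8aR)-5-[2-(TBSO)ethyl]-2,5,8a-trimethyl-2-[(4S)-2-thioxo-1,3-dioxolan-4-yl]octahydro-2H-chromen-6-yl}-2-methylpropanoate | S=C1OC[C@H](O1)[C@@]2(C)CC[C@@H]3[C@@](C)(CCO[Si](C)(C)C(C)(C)C)[C@@H](C(C)(C)C(=O)OCC[Si](C)(C)C)CC[C@@]3(C)O2 | intermediate
29 | TMSE 2-{(2R,4aR,5S,6S,8aR)-5-[2-(TBSO)ethyl]-2-ethenyl-2,5,8a-trimethyloctahydro-2H-chromen-6-yl}-2-methylpropanoate | C=C[C@@]1(C)CC[C@@H]2[C@@](C)(CCO[Si](C)(C)C(C)(C)C)[C@@H](C(C)(C)C(=O)OCC[Si](C)(C)C)CC[C@@]2(C)O1 | intermediate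
30 | 2-[(2R,4aR,5S,6S,8aR)-2-ethenyl-5-(2-hydroxyethyl)-2,5,8a-trimethyloctahydro-2H-chromen-6-yl]-2-methylpropanoic acid | C=C[C@@]1(C)CC[C@@H]2[C@@](C)(CCO)[C@@H](C(C)(C)C(=O)O)CC[C@@]2(C)O1 | intermediate
31 | 2-[(2R,4aR,5S,6S,8aR)-5-(carboxymethyl)-2-ethenyl-2,5,8a-trimethyloctahydro-2H-chromen-6-yl]-2-methylpropanoic acid | C=C[C@@]1(C)CC[C@@H]2[C@@](C)(CC(=O)O)[C@@H](C(C)(C)C(=O)O)CC[C@@]2(C)O1 | target

**Totals and risks**

Total step count: 19. Longest linear sequence: 19 steps (from 1; the route is linear).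

Steps most likely to fail:

Step 9. Facial selectivity at C8 may be poor, because ring B can also react through the other chair, in which the C10 methyl group and not the C10 arm is axial and methyl would then enter from the α face. Fallback, setting out from 17 and returning at 18: the C8–O bond is made intramolecularly from the C10 arm, so it can only form cis to it. Lombardo methylenation (Zn, CH2Br2, TiCl4) of 17 would give the exocyclic alkene F1. Camphorsulfonic acid in MeOH would remove the TBS group and leave the primary alcohol F2. TEMPO with PhI(OAc)2 in aqueous MeCN would oxidise it to the carboxylic acid F3. A catalytic amount of TfOH in CH2Cl2 would protonate the 1,1-disubstituted alkene, and the carboxyl group would trap the C8 cation as the bridged δ-lactone F4, fixing C8–O as α and C8–CH3 as β. LiBH4 would reduce the lactone, but not the neopentylic TMSE ester, to the diol F5, and TBSCl with imidazole would silylate its primary hydroxyl to give 18.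

Step 7. The conjugate addition creates a quaternary carbon next to the branched C5 and may be slow or incomplete, with recovery of enone or 1,2-addition instead. Fallback, setting out from 14 and returning at 15: the methyl group is brought in as a cyclopropane methylene. Corey–Chaykovsky cyclopropanation (Me3S(O)I, NaH, DMSO) would add CH2 across C9=C10 on the face opposite the C5 side chain to give the cyclopropyl ketone F6. SmI2 in THF/HMPA would then cleave the exocyclic cyclopropane bond at C9, leaving a methyl group on C10 and the samarium enolate, which TMSCl would silylate to 15.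

Step 15. The ring closure may be slow, because ring B has to leave its preferred chair, so rearrangement of the protonated epoxide or loss of the silyl ether could compete. Fallback, setting out from 25 and returning at 29: ring C is closed by allylic substitution instead. ClCO2Me with pyridine would convert the primary allylic hydroxyl into the allylic methyl carbonate F7. Zerovalent palladium from Pd2(dba)3·CHCl3, with a C2-symmetric trans-1,2-diaminocyclohexane bis(2-diphenylphosphinobenzamide) ligand, would ionise it to the π-allyl complex. The C8 hydroxyl would attack the tertiary terminus to give the vinyl ether 29 directly, the ligand enantiomer being chosen to give 13R.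

**Further compounds**

F1 | step 9 | TMSE 2-{(1S,2R,3S)-2-[2-(TBSO)ethyl]-2-methyl-4-methylidene-3-(prop-2-en-1-yl)cyclohexyl}-2-methylpropanoate | C=CC[C@@H]1[C@@](C)(CCO[Si](C)(C)C(C)(C)C)[C@@H](C(C)(C)C(=O)OCC[Si](C)(C)C)CCC1=C
F2 | step 9 | TMSE 2-{(1S,2R,3S)-2-(2-hydroxyethyl)-2-methyl-4-methylidene-3-(prop-2-en-1-yl)cyclohexyl}-2-methylpropanoate | C=CC[C@@H]1[C@@](C)(CCO)[C@@H](C(C)(C)C(=O)OCC[Si](C)(C)C)CCC1=C
F3 | step 9 | {(1R,2S,6S)-1-methyl-3-methylidene-6-[2-methyl-1-oxo-1-(TMSE-oxy)propan-2-yl]-2-(prop-2-en-1-yl)cyclohexyl}acetic acid | C=CC[C@@H]1[C@@](C)(CC(=O)O)[C@@H](C(C)(C)C(=O)OCC[Si](C)(C)C)CCC1=C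
F4 | step 9 | bridged δ-lactone (2-oxabicyclo[3.3.1]nonan-3-one; lactone oxygen on C8, carbonyl C2, bridging the α face; C8 methyl and C9 allyl β) | C=CC[C@@H]1[C@@](C)(CC2=O)[C@@H](C(C)(C)C(=O)OCC[Si](C)(C)C)CC[C@@]1(C)O2
F5 | step 9 | TMSE 2-{(1S,2S,3R,4R)-4-hydroxy-2-(2-hydroxyethyl)-2,4-dimethyl-3-(prop-2-en-1-yl)cyclohexyl}-2-methylpropanoate | C=CC[C@@H]1[C@@](C)(CCO)[C@@H](C(C)(C)C(=O)OCC[Si](C)(C)C)CC[C@@]1(C)O
F6 | step 7 | cyclopropyl ketone (bicyclo[4.1.0]heptan-2-one; CH2 bridging C9 and C10 on the β face) | C1[C@@H]2[C@@]1(CCO[Si](C)(C)C(C)(C)C)[C@@H](C(C)(C)C(=O)OCC[Si](C)(C)C)CCC2=O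
F7 | step 15 | methyl carbonate of the primary allylic hydroxyl of 25 | C/C(CC[C@@H]1[C@@](C)(CCO[Si](C)(C)C(C)(C)C)[C@@H](C(C)(C)C(=O)OCC[Si](C)(C)C)CC[C@@]1(C)O)=C\COC(=O)OC
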